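## Retrosynthetic overview

1. The strategy rests on ring B (C5–C10) of the trans-decalin, where the C5 methyl and the C7 isopropenyl sit 1,3-cis beside the 8,9-cis-diol: one bond that the target lacks, C8–C11, turns ring B plus its side chain into the bicyclo[4.1.0]heptane of (+)-3-carene, whose C1 is C7 in the correct absolute configuration.
2. Disconnections: the C9 ester (Z acid from syn-carbocupration of a 2-ynoate); isopropenyl back to a C11 tertiary alcohol; 8,9-diol back to the 8-ene; 8-ene plus C11–OH back to a C9 cyclopropyl carbinol by restoring C8–C11; C9–OH/C10–H back to a 9(10)-ene; ring A back to caran-4-one and (E)-pent-3-en-2-one.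
3. Ring order: ring B is bought together with the temporary cyclopropane; ring A is closed on it by Michael addition (C4–C5) and aldol condensation (C1–C10); the three-membered ring is opened last, in a step that closes no ring.

Key step: step 10

Remark: eremophilane numbering is used from compound 7 on (carane C3, C4, C5, C6, C1, C2, C7 become C5, C10, C9, C8, C7, C6, C11); "8,11-cyclo" means the extra C8–C11 bond, β is the decalin face carrying the C5 methyl, and the organoboranes of steps 1 and 9 are drawn as monoalkylboranes.

## Route

Step 1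
Reactants: 1 (+)-3-carene
Product: 3 (1S,3R,4R,6R)-3,7,7-trimethylbicyclo[4.1.0]heptan-4-ol (4-isocaranol), via 4-isocaranylborane 2 (not isolated)
Conditions: BH3·THF, THF, 0 °C to rt; then NaOH, H2O2, H2O, 0 °C to rt
Reagents that add atoms: hydrogen peroxide, OO
Why: Brown hydroboration–oxidation places boron on the less substituted alkene carbon and adds H and B syn on the face away from the CMe2 bridge, so the C4 hydroxyl (formed with retention) should end trans to the cyclopropane and to the C3 methyl.

Step 2
Reactants: 3 4-isocaranol
Product: 4 (1S,3R,6R)-3,7,7-trimethylbicyclo[4.1.0]heptan-4-one (caran-4-one)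
Conditions: nPr4N[RuO4] (cat.), NMO, 4 Å molecular sieves, CH2Cl2, rt
Reagents that add atoms: none
Why: Ley–Griffith oxidation of a secondary alcohol under neutral conditions should spare the cyclopropane; the α-methyl centre becomes trigonal in the next step, so its possible epimerisation is harmless.

Step 3
Reactants: 4 caran-4-one
Product: 5 (1S,6R)-3,7,7-trimethyl-4-(trimethylsilyloxy)bicyclo[4.1.0]hept-3-ene
Conditions: TMSCl, NaI, Et3N, MeCN, rt
Reagents that add atoms: chlorotrimethylsilane, C[Si](C)(C)Cl
Why: Silyl enol ether formation with iodotrimethylsilane generated in the flask is equilibrating and should favour the tetrasubstituted enol ether toward the methyl-bearing carbon, as with 2-methylcyclohexanone; no stereocentre is set.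

Step 4
Reactants: 5 silyl enol ether; 6 (E)-pent-3-en-2-one
Product: 8 (1S,3R,6R)-3,7,7-trimethyl-3-[(2S)-4-oxopentan-2-yl]bicyclo[4.1.0]heptan-4-one (1,5-diketone), via trichlorotitanium enolate 7 (not isolated)
Conditions: TiCl4, CH2Cl2, −78 °C; then H2O
Reagents that add atoms: none
Why: Mukaiyama–Michael addition, in which the TiCl4-bound enone is attacked by the enol ether on the face opposite the CMe2 bridge (setting C5, methyl cis to the cyclopropane) through the compact open transition state that gives the cis-dimethyl relationship (C4) with enol ethers of 2-methylcyclohexanones.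

Step 5
Reactants: 8 1,5-diketone
Product: 10 tricyclic enone 8,11-cycloeremophil-1(10)-en-2-one (4β,5β-dimethyl and β-fused CMe2 bridge), via ketol 9 (not isolated)
Conditions: KOH, MeOH, reflux
Reagents that add atoms: none
Why: Intramolecular aldol condensation, the second half of a Robinson annulation: the methyl ketone enolate closes ring A on the C10 carbonyl in a 6-(enolendo)-exo-trig mode and the ketol loses water by E1cB, so C10 becomes trigonal and no new stereocentre survives.

Step 6
Reactants: 10 tricyclic enone
Product: 12 β,γ-enone 8,11-cycloeremophil-9-en-2-one, via potassium dienolate 11 (not isolated)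
Conditions: KOtBu, tBuOH, rt; then cold aq. AcOH
Reagents that add atoms: none
Why: Deconjugation of an enone: γ-deprotonation at C9 gives the extended dienolate and fast kinetic protonation at the α-carbon C1 should leave the double bond at C9–C10, as in the conversion of steroidal 4-en-3-ones to 5-en-3-ones; no stereocentre is set.

Step 7
Reactants: 12 β,γ-enone
Product: 13 8,11-cycloeremophil-9-en-2α-ol (axial alcohol, trans to the C5 methyl)
Conditions: Li[HB(sBu)3], THF, −78 °C; then H2O
Reagents that add atoms: none
Why: Reduction with a bulky trialkylborohydride delivers hydride along the equatorial trajectory and should give the axial 2α-alcohol, as with 3-keto-5-ene steroids, while the low temperature outruns base-induced reconjugation.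

Step 8
Reactants: 13 axial alcohol
Product: 14 2α-(tert-butyldimethylsilyloxy)-8,11-cycloeremophil-9-ene
Conditions: TBSOTf, 2,6-lutidine, CH2Cl2, −78 to 0 °C
Reagents that add atoms: tert-butyldimethylsilyl triflate, CC(C)(C)[Si](C)(C)OS(=O)(=O)C(F)(F)F
Why: Silylation of a hindered axial secondary alcohol with a silyl triflate and a non-nucleophilic base; the buffered medium should leave the vinylcyclopropane intact.

Step 9
Reactants: 14 silyl ether
Product: 16 2α-(tert-butyldimethylsilyloxy)-8,11-cycloeremophilan-9α-ol (10α-H, trans-fused), via C9 alkylborane 15 (not isolated)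
Conditions: BH3·THF, THF, 0 °C to rt; then NaOH, H2O2, H2O
Reagents that add atoms: hydrogen peroxide, OO
Why: Brown hydroboration–oxidation of a 2-carene-type alkene: boron goes to the less substituted C9 and H and B add syn on the α face, away from the axial C5 methyl and the CMe2 bridge, which should set the 10α-hydrogen (trans ring fusion) and the 9α-hydroxyl.

Step 10
Reactants: 16 cyclopropyl carbinol
Product: 18 2α-(tert-butyldimethylsilyloxy)eremophil-8-en-11-ol (7β side chain, 10α-H), via C9 mesylate 17 (not isolated)
Conditions: Ms2O, Et3N, THF, −30 °C; then H2O, acetone, NaHCO3, −30 °C to rt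
Reagents that add atoms: water, O
Why: Sulfonylation of the C9 carbinol gives a cyclopropylcarbinyl mesylate that ionises once water is present; in the bisected cation the exocyclic C8–C11 bond breaks, the 8,9-double bond forms and water adds to the tertiary C11 terminus (cyclopropylcarbinyl-to-homoallyl rearrangement, the ionic step of the Julia olefin synthesis). The closest known case is the hydrolytic opening of 2-carene oxide to p-menth-2-ene-1,8-diol, where the same gem-dimethylcyclopropane bond is cut next to a developing ring cation. No ring is closed: the only ring event is the opening of the cyclopropane, which converts the carane-fused tricycle into the eremophilane decalin. No stereocentre is created (C11 carries two methyls, C8 and C9 become trigonal); C7 keeps the carene configuration because its bond to C11 is not involved, so the side chain stays on the β face cis to the C5 methyl, and C10 is untouched. The step needs cleavage of C8–C11 and not of the ring bond C7–C8 (which would enlarge ring B), and capture at C11 and not return at C9, proton loss from a methyl or a 1,2-hydride shift from C10; the first is secured by the tertiary cation that only C11 can carry and by the exocyclic bond standing nearly parallel to the vacant orbital at C9 while C7–C8 lies near its nodal plane, the second by strain release, the water-rich bicarbonate-buffered medium and the low temperature.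

Step 11
Reactants: 18 homoallylic tertiary alcohol
Product: 19 2α-(tert-butyldimethylsilyloxy)eremophilane-8α,9α,11-triol
Conditions: OsO4 (cat.), NMO, acetone/H2O, rt
Reagents that add atoms: osmium tetroxide, O=[Os](=O)(=O)=O; N-methylmorpholine N-oxide, C[N+]1([O-])CCOCC1; water, O
Why: Upjohn dihydroxylation adds both oxygens syn on the α face, opposite the axial C5 methyl and the pseudoaxial C7 side chain, which should set C8 and C9; the tertiary alcohol is inert and no second alkene is present.

Step 12
Reactants: 20 methyl pent-2-ynoate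
Product: 22 methyl (Z)-3-methylpent-2-enoate, via vinylcuprate 21 (not isolated)
Conditions: Me2CuLi (from CuI, MeLi), THF, −78 °C; then aq. NH4Cl, −78 °C
Reagents that add atoms: lithium dimethylcuprate, [Li+].C[Cu-]C
Why: Syn-carbocupration of a 2-ynoate puts methyl on C3 and copper on C2 on the same side, and protonation with retention at −78 °C (before the vinylcopper can equilibrate through the allenoate) should give the Z alkene with ethyl cis to the ester.

Step 13
Reactants: 22 methyl (Z)-3-methylpent-2-enoate
Product: 23 (Z)-3-methylpent-2-enoic acid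
Conditions: LiOH, THF/MeOH/H2O, rt; then aq. HCl
Reagents that add atoms: lithium hydroxide, [Li+].[OH-]
Why: Saponification by acyl–oxygen cleavage at room temperature, mild enough that the trisubstituted Z alkene should neither isomerise nor deconjugate.

Step 14
Reactants: 23 (Z)-3-methylpent-2-enoic acid
Product: 24 (Z)-3-methylpent-2-enoyl chloride
Conditions: (COCl)2, DMF (cat.), CH2Cl2, 0 °C to rt
Reagents that add atoms: oxalyl chloride, ClC(=O)C(Cl)=O
Why: Acid chloride formation through the Vilsmeier-type chloroiminium species; no amine base is present, so the vinylketene pathway that would scramble the alkene is avoided, and the chloride is used at once.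

Step 15
Reactants: 19 triol; 24 (Z)-3-methylpent-2-enoyl chloride
Product: 26 2α-(tert-butyldimethylsilyloxy)-8α,11-dihydroxyeremophilan-9α-yl (Z)-3-methylpent-2-enoate, via stannylene acetal 25 (not isolated)
Conditions: Bu2SnO, toluene, reflux (−H2O); then 24, toluene, 0 °C
Reagents that add atoms: none
Why: Stannylene-acetal-mediated monoacylation: the five-membered dibutylstannylene of the cis-diol raises the nucleophilicity of the equatorial, less hindered C9 oxygen (C8–O is flanked by the bulky C7 substituent), the tertiary C11 hydroxyl is inert, and the base-free conditions should keep the Z geometry.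

Step 16
Reactants: 26 C9 mono-ester
Product: 27 2α-(tert-butyldimethylsilyloxy)-11-hydroxy-8α-(triethylsilyloxy)eremophilan-9α-yl (Z)-3-methylpent-2-enoate
Conditions: TESOTf, 2,6-lutidine, CH2Cl2, −78 °C
Reagents that add atoms: triethylsilyl triflate, CC[Si](CC)(CC)OS(=O)(=O)C(F)(F)F
Why: Silylation of the secondary C8 hydroxyl in preference to the tertiary C11 hydroxyl at low temperature; the non-nucleophilic base should not trigger 1,2-acyl migration from O9 to O8.

Step 17
Reactants: 27 tertiary alcohol
Product: 28 2α-(tert-butyldimethylsilyloxy)-8α-(triethylsilyloxy)eremophil-11(12)-en-9α-yl (Z)-3-methylpent-2-enoate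
Conditions: MeO2CN–SO2NEt3 (Burgess reagent), benzene, 50 °C
Reagents that add atoms: none
Why: Burgess dehydration by syn elimination of the tertiary sulfamate: six methyl hydrogens compete with one ring hydrogen at C7 that is crowded by the C8 silyloxy group, so the isopropenyl group should predominate, and the neutral conditions spare both silyl ethers and the enoate.

Step 18
Reactants: 28 bis-silyl ether
Product: 29 target, (1S,2R,3R,4aR,5S,7S,8aR)-2,7-dihydroxy-4a,5-dimethyl-3-(prop-1-en-2-yl)decahydronaphthalen-1-yl (2Z)-3-methylpent-2-enoate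
Conditions: HF·pyridine, pyridine, THF, 0 °C to rt
Reagents that add atoms: none
Why: Fluoride-driven desilylation removes the triethylsilyl and the tert-butyldimethylsilyl ether in one operation; the buffered, non-basic medium should prevent migration of the acyl group from O9 to the neighbouring cis O8 and leave the isopropenyl group alone.

## Compound list

1 | (+)-3-carene, (1S,6R)-3,7,7-trimethylbicyclo[4.1.0]hept-3-ene | CC1=CC[C@@H]2[C@H](C1)C2(C)C | starting material
2 | 4-isocaranylborane (boron on C4, trans to the CMe2 bridge) | C[C@@H]1C[C@H]2[C@@H](C[C@H]1B)C2(C)C | intermediate (not isolated)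
3 | (1S,3R,4R,6R)-3,7,7-trimethylbicyclo[4.1.0]heptan-4-ol (4-isocaranol) | C[C@@H]1C[C@H]2[C@@H](C[C@H]1O)C2(C)C | intermediate
4 | (1S,3R,6R)-3,7,7-trimethylbicyclo[4.1.0]heptan-4-one (caran-4-one) | C[C@@H]1C[C@H]2[C@@H](CC1=O)C2(C)C | intermediate
5 | (1S,6R)-3,7,7-trimethyl-4-(trimethylsilyloxy)bicyclo[4.1.0]hept-3-ene | CC1=C(O[Si](C)(C)C)C[C@@H]2[C@H](C1)C2(C)C | intermediate
6 | (E)-pent-3-en-2-one | C/C=C/C(C)=O | starting material
7 | trichlorotitanium (Z)-enolate of the Michael adduct | CC1(C)[C@H]2C[C@](C)([C@@H](C)/C=C(/C)O[Ti](Cl)(Cl)Cl)C(=O)C[C@@H]12 | intermediate (not isolated)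
8 | (1S,3R,6R)-3,7,7-trimethyl-3-[(2S)-4-oxopentan-2-yl]bicyclo[4.1.0]heptan-4-one | CC1(C)[C@H]2C[C@](C)([C@@H](C)CC(C)=O)C(=O)C[C@@H]12 | intermediate
9 | 10β-hydroxy-8,11-cycloeremophilan-2-one (cis-fused ketol) | CC1(C)[C@H]2C[C@]3(C)[C@@H](C)CC(=O)C[C@]3(O)C[C@@H]12 | intermediate (not isolated)
10 | 8,11-cycloeremophil-1(10)-en-2-one | CC1(C)[C@H]2C[C@]3(C)[C@@H](C)CC(=O)C=C3C[C@@H]12 | intermediate
11 | potassium 8,11-cycloeremophila-1,9-dien-2-olate | [K+].CC1(C)[C@H]2C[C@]3(C)[C@@H](C)CC([O-])=CC3=C[C@@H]12 | intermediate (not isolated)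
12 | 8,11-cycloeremophil-9-en-2-one | CC1(C)[C@H]2C[C@]3(C)[C@@H](C)CC(=O)CC3=C[C@@H]12 | intermediate
13 | 8,11-cycloeremophil-9-en-2α-ol | CC1(C)[C@H]2C[C@]3(C)[C@@H](C)C[C@H](O)CC3=C[C@@H]12 | intermediate
14 | 2α-(tert-butyldimethylsilyloxy)-8,11-cycloeremophil-9-ene | CC1(C)[C@H]2C[C@]3(C)[C@@H](C)C[C@H](O[Si](C)(C)C(C)(C)C)CC3=C[C@@H]12 | intermediate
15 | 9α-boryl-2α-(tert-butyldimethylsilyloxy)-8,11-cycloeremophilane | CC1(C)[C@H]2C[C@]3(C)[C@@H](C)C[C@H](O[Si](C)(C)C(C)(C)C)C[C@H]3[C@H](B)[C@@H]12 | intermediate (not isolated)
16 | 2α-(tert-butyldimethylsilyloxy)-8,11-cycloeremophilan-9α-ol | CC1(C)[C@H]2C[C@]3(C)[C@@H](C)C[C@H](O[Si](C)(C)C(C)(C)C)C[C@H]3[C@H](O)[C@@H]12 | intermediate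
17 | 9α-methanesulfonate of 16 | CC1(C)[C@H]2C[C@]3(C)[C@@H](C)C[C@H](O[Si](C)(C)C(C)(C)C)C[C@H]3[C@H](OS(C)(=O)=O)[C@@H]12 | intermediate (not isolated)
18 | 2α-(tert-butyldimethylsilyloxy)eremophil-8-en-11-ol | CC(C)(O)[C@H]1C[C@]2(C)[C@@H](C)C[C@H](O[Si](C)(C)C(C)(C)C)C[C@H]2C=C1 | intermediate
19 | 2α-(tert-butyldimethylsilyloxy)eremophilane-8α,9α,11-triol | CC(C)(O)[C@H]1C[C@]2(C)[C@@H](C)C[C@H](O[Si](C)(C)C(C)(C)C)C[C@H]2[C@H](O)[C@@H]1O | intermediate
20 | methyl pent-2-ynoate | CCC#CC(=O)OC | starting material
21 | lithium methyl[1-(methoxycarbonyl)-2-methylbut-1-enyl]cuprate (new methyl and copper cis) | [Li+].CC/C(C)=C(/[Cu-]C)C(=O)OC | intermediate (not isolated)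
22 | methyl (Z)-3-methylpent-2-enoate | COC(=O)/C=C(/C)CC | intermediate
23 | (Z)-3-methylpent-2-enoic acid | OC(=O)/C=C(/C)CC | intermediate
24 | (Z)-3-methylpent-2-enoyl chloride | ClC(=O)/C=C(/C)CC | intermediate
25 | 8α,9α-O-dibutylstannylene acetal of 19 | CC(C)(O)[C@H]1C[C@]2(C)[C@@H](C)C[C@H](O[Si](C)(C)C(C)(C)C)C[C@H]2[C@@H]3O[Sn](CCCC)(CCCC)O[C@H]13 | intermediate (not isolated)
26 | 2α-(tert-butyldimethylsilyloxy)-8α,11-dihydroxyeremophilan-9α-yl (Z)-3-methylpent-2-enoate | CC(C)(O)[C@H]1C[C@]2(C)[C@@H](C)C[C@H](O[Si](C)(C)C(C)(C)C)C[C@H]2[C@H](OC(=O)/C=C(/C)CC)[C@@H]1O | intermediate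
27 | 2α-(tert-butyldimethylsilyloxy)-11-hydroxy-8α-(triethylsilyloxy)eremophilan-9α-yl (Z)-3-methylpent-2-enoate | CC(C)(O)[C@H]1C[C@]2(C)[C@@H](C)C[C@H](O[Si](C)(C)C(C)(C)C)C[C@H]2[C@H](OC(=O)/C=C(/C)CC)[C@@H]1O[Si](CC)(CC)CC | intermediate
28 | 2α-(tert-butyldimethylsilyloxy)-8α-(triethylsilyloxy)eremophil-11(12)-en-9α-yl (Z)-3-methylpent-2-enoate | C=C(C)[C@H]1C[C@]2(C)[C@@H](C)C[C@H](O[Si](C)(C)C(C)(C)C)C[C@H]2[C@H](OC(=O)/C=C(/C)CC)[C@@H]1O[Si](CC)(CC)CC | intermediate
29 | CNP0129603.1, (1S,2R,3R,4aR,5S,7S,8aR)-2,7-dihydroxy-4a,5-dimethyl-3-(prop-1-en-2-yl)decahydronaphthalen-1-yl (2Z)-3-methylpent-2-enoate | C=C(C)[C@H]1C[C@]2(C)[C@@H](C)C[C@H](O)C[C@H]2[C@H](OC(=O)/C=C(/C)CC)[C@@H]1O | target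

## Step count and risks

Total step count: 18. Longest linear sequence: 15 steps (steps 1 to 11 and 15 to 18); the acid branch (steps 12 to 14) joins at step 15.

Steps most likely to fail:

Step 10. After ionisation the cation may collapse back at C9, lose a methyl proton, or undergo a 1,2-hydride shift from C10 instead of taking up water at C11; the transient sulfonate may also be hard to form cleanly next to the ring fusion. The fallback sets out from 16 and returns at 18. The carbinol 16 would be submitted to the anhydrous halide variant of the same rearrangement (Julia olefin synthesis: PBr3, LiBr, 2,4,6-collidine, Et2O, −40 °C, then ZnBr2, 0 °C), so that bromide instead of water ends the sequence irreversibly at the tertiary terminus and should give 2α-(tert-butyldimethylsilyloxy)-11-bromoeremophil-8-ene F4. Silver-assisted hydrolysis of this tertiary bromide (AgNO3, aqueous acetone, rt) should then deliver 18.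

Step 17. The elimination may turn toward the C7 hydrogen and give the tetrasubstituted isopropylidene isomer, or ionisation at C11 may start acyl or silyl migration in the crowded C7–C9 region. The fallback sets out from 19 and returns at 29; it changes the order so that the alkene is made before the ester is attached. Triol 19 and carbonyldiimidazole should give the 8α,9α-cyclic carbonate F5 with the tertiary alcohol free. A pyridine-mediated elimination through the chlorosulfite (SOCl2, pyridine, −20 °C) on this compact, ester-free substrate should give the isopropenyl carbonate F6, from which a regioisomer can be removed before the acid is spent. K2CO3 in methanol should free the isopropenyl diol F7, stannylene-mediated acylation with 24 as in step 15 should give the 9-monoester F8, and HF·pyridine removes its single silyl group to give 29.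

Step 4. Enolisation of 4 toward C9 (next to the cyclopropane) in step 3 would carry the wrong regioisomer into the addition, and the open transition state may control C4 poorly. The fallback sets out from 4 and returns at 10; it uses a covalent blocking group and a reversible enolate Michael addition. Formylation of 4 at its only α-methylene (HCO2Et, NaH) should give the hydroxymethylene ketone F1, and condensation with N-methylaniline the N-methylanilinomethylene ketone F2, in which only the methyl-bearing α-carbon can be deprotonated. Michael addition to 6 with KOtBu in tBuOH, conditions under which 2-methylcycloalkanones are known to favour the cis-dimethyl adduct, should give the blocked diketone F3. Hot aqueous-methanolic KOH then removes the blocking group and performs the aldol condensation to give 10.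

## Further compounds

F1 | step 4 | 5-(hydroxymethylene)caran-4-one (enol geometry not fixed) | C[C@@H]1C[C@H]2[C@@H](C(=CO)C1=O)C2(C)C
F2 | step 4 | 5-[(N-methylanilino)methylene]caran-4-one (enamine geometry not fixed) | C[C@@H]1C[C@H]2[C@@H](C(=CN(C)c3ccccc3)C1=O)C2(C)C
F3 | step 4 | 9-[(N-methylanilino)methylene] derivative of diketone 8 | CC1(C)[C@H]2C[C@](C)([C@@H](C)CC(C)=O)C(=O)C(=CN(C)c3ccccc3)[C@@H]12
F4 | step 10 | 2α-(tert-butyldimethylsilyloxy)-11-bromoeremophil-8-ene | CC(C)(Br)[C@H]1C[C@]2(C)[C@@H](C)C[C@H](O[Si](C)(C)C(C)(C)C)C[C@H]2C=C1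
F5 | step 17 | 8α,9α-cyclic carbonate of 19 | CC(C)(O)[C@H]1C[C@]2(C)[C@@H](C)C[C@H](O[Si](C)(C)C(C)(C)C)C[C@H]2[C@@H]3OC(=O)O[C@H]13
F6 | step 17 | 2α-(tert-butyldimethylsilyloxy)eremophil-11(12)-ene-8α,9α-diyl carbonate | C=C(C)[C@H]1C[C@]2(C)[C@@H](C)C[C@H](O[Si](C)(C)C(C)(C)C)C[C@H]2[C@@H]3OC(=O)O[C@H]13
F7 | step 17 | 2α-(tert-butyldimethylsilyloxy)eremophil-11(12)-ene-8α,9α-diol | C=C(C)[C@H]1C[C@]2(C)[C@@H](C)C[C@H](O[Si](C)(C)C(C)(C)C)C[C@H]2[C@H](O)[C@@H]1O
F8 | step 17 | 2α-(tert-butyldimethylsilyloxy)-8α-hydroxyeremophil-11(12)-en-9α-yl (Z)-3-methylpent-2-enoate | C=C(C)[C@H]1C[C@]2(C)[C@@H](C)C[C@H](O[Si](C)(C)C(C)(C)C)C[C@H]2[C@H](OC(=O)/C=C(/C)CC)[C@@H]1O
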